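**Retrosynthetic overview**
Target = epicatechin-(4β→8)-epicatechin 3-O-gallate-(4β→8)-epicatechin 3-O-gallate; the last operations are esterification of the middle 3-OH with protected gallic acid and hydrogenolysis of 19 benzyl ethers.
Ring B and the 3-OH of the middle unit (unit M) are added to a 4H-chromene by face-selective epoxidation and syn aryl delivery from a triarylalane (C-3, then C-2).
Key disconnection: ring C of unit M is cut at O-1–C-2 and C-4–C-4a, giving phenol 6 (top unit carrying ring A of unit M at C-4) and enal 12 (bottom-unit gallate carrying C-2–C-3–C-4 of unit M at C-8); an amine-catalysed Friedel–Crafts conjugate addition/hemiacetalisation joins them and sets C-4.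
Enabling feature: ring A of unit M is a phloroglucinol ring whose free phenolic O-1 and adjacent unsubstituted C-4a act as an O,C-1,3-dinucleophile, and C-4 is benzylic to C-8 of the bottom unit, so C-2–C-3–C-4 can be carried as a cinnamaldehyde-type enal.
Ring order: all rings of the top and bottom units come from (−)-epicatechin; ring A of unit M from 3,5-bis(benzyloxy)phenol (step 4); ring C of unit M closes in step 8; ring B of unit M is attached in step 10.

Key step: step 8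

Remark: the SMILES is read as three (2R,3R) flavan units joined by two 4β (3,4-trans) C-4→C-8 bonds, with gallates on the middle and bottom units; the route is built for this single stereoisomer.
Assumption: compounds 1, 5, 8, 10 and 17 and all reagents and catalysts are purchased.
Abbreviations: Bn = benzyl; unit T, unit M, unit B = top, middle, bottom flavan unit; "unit T-4β-yl" = 3,5,7,3',4'-penta-O-benzylepicatechin-4β-yl; "unit B-8-yl" = 5,7,3',4'-tetra-O-benzyl-3-O-[3,4,5-tris(benzyloxy)benzoyl]epicatechin-8-yl.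

**Step 1**
Reactants: 1 (−)-epicatechin
Product: 2 5,7,3',4'-tetra-O-benzyl-(−)-epicatechin
Conditions: BnBr, K2CO3, DMF, 0 °C to rt
Reagents that add atoms: benzyl bromide BrCc1ccccc1
Why: Williamson ether synthesis; the four phenols are far more acidic than the 3-OH, so only they are alkylated and C-2 and C-3 are untouched.

**Step 2**
Reactants: 2 5,7,3',4'-tetra-O-benzyl-(−)-epicatechin
Product: 3 3,5,7,3',4'-penta-O-benzyl-(−)-epicatechin
Conditions: NaH, BnBr, DMF, 0 °C to rt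
Reagents that add atoms: benzyl bromide BrCc1ccccc1
Why: Williamson ether synthesis of the secondary alkoxide masks the 3-OH of unit T as an ether that falls in the final hydrogenolysis; no stereocentre is touched.

**Step 3**
Reactants: 3 3,5,7,3',4'-penta-O-benzyl-(−)-epicatechin
Product: 4 4β-(2-ethoxyethoxy)-3,5,7,3',4'-penta-O-benzylepicatechin
Conditions: DDQ, 2-ethoxyethanol, CH2Cl2, rt
Reagents that add atoms: 2-ethoxyethanol CCOCCO
Why: DDQ benzylic oxidation; hydride abstraction from C-4 gives the ring-A-stabilised cation, which the alcohol traps anti to the 3-benzyloxy group, so the new C-4 substituent is β (3,4-trans).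

**Step 4**
Reactants: 4 4β-(2-ethoxyethoxy)-3,5,7,3',4'-penta-O-benzylepicatechin; 5 3,5-bis(benzyloxy)phenol (excess)
Product: 6 4β-[2,4-bis(benzyloxy)-6-hydroxyphenyl]-3,5,7,3',4'-penta-O-benzylepicatechin
Conditions: TMSOTf (cat.), CH2Cl2, −78 to −40 °C, then Et3N
Reagents that add atoms: none
Why: Lewis-acid Friedel–Crafts arylation at C-4 of a 4-alkoxyflavan; the regenerated C-4 cation is attacked by the phenol carbon ortho to OH (less hindered than the carbon between the two benzyloxy groups), anti to the 3-substituent, giving the 4β-aryl compound.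

**Step 5**
Reactants: 2 5,7,3',4'-tetra-O-benzyl-(−)-epicatechin
Product: 7 8-bromo-5,7,3',4'-tetra-O-benzylepicatechin
Conditions: N-bromosuccinimide, CH2Cl2, −78 °C to rt
Reagents that add atoms: N-bromosuccinimide BrN1C(=O)CCC1=O
Why: Electrophilic aromatic bromination occurs at C-8, the preferred site of the phloroglucinol-type ring A of benzylated flavan-3-ols; no stereocentre is touched.

**Step 6**
Reactants: 7 8-bromo-5,7,3',4'-tetra-O-benzylepicatechin; 8 3,4,5-tris(benzyloxy)benzoic acid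
Product: 9 8-bromo-5,7,3',4'-tetra-O-benzylepicatechin 3-O-[3,4,5-tris(benzyloxy)benzoate]
Conditions: DCC, DMAP (cat.), CH2Cl2, rt
Reagents that add atoms: none
Why: Steglich esterification of the 3-OH installs the bottom gallate with retention at C-3.

**Step 7**
Reactants: 9 8-bromo-5,7,3',4'-tetra-O-benzylepicatechin 3-O-[3,4,5-tris(benzyloxy)benzoate]; 10 (E)-2-(3,3-diethoxyprop-1-en-1-yl)-4,4,5,5-tetramethyl-1,3,2-dioxaborolane
Product: 12 (E)-3-(unit B-8-yl)prop-2-enal, via diethyl acetal 11 (not isolated)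
Conditions: Pd(OAc)2 (5 mol %), 2-dicyclohexylphosphino-2',6'-dimethoxybiphenyl (SPhos), K3PO4, toluene/H2O, 80 °C; then 1 M HCl, THF, rt
Reagents that add atoms: water O
Why: Suzuki–Miyaura coupling (the bulky biarylphosphine copes with the di-ortho-substituted electron-rich bromide) transfers the alkenyl group with retention of E geometry, and mild acid hydrolyses the acetal to the enal.

**Step 8**
Reactants: 6 4β-[2,4-bis(benzyloxy)-6-hydroxyphenyl]-3,5,7,3',4'-penta-O-benzylepicatechin; 12 (E)-3-(unit B-8-yl)prop-2-enal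
Product: 14 5,7-bis(benzyloxy)-4-(unit B-8-yl)-8-(unit T-4β-yl)chroman-2-ol (ring C of unit M; C-4 as in the target; both C-2 anomers), via hydroxy aldehyde 13 (not isolated)
Conditions: (S)-2-[diphenyl(trimethylsilyloxy)methyl]pyrrolidine (20 mol %), 4-nitrobenzoic acid (20 mol %), toluene, 0 °C to rt
Reagents that add atoms: none
Why: The amine condenses with enal 12 to an E-configured s-trans iminium ion whose β-carbon (future C-4, benzylic to C-8 of unit B) is attacked by the ring carbon ortho to the free hydroxyl of 6 (Friedel–Crafts conjugate addition, forming C-4–C-4a), and hydrolysis of the resulting enamine releases hydroxy aldehyde 13, whose phenolic O-1 adds to the aldehyde carbon (forming O-1–C-2). The closest known reaction type is the prolinol-silyl-ether-catalysed Friedel–Crafts alkylation/hemiacetalisation of electron-rich phenols and naphthols with β-aryl enals to 4-aryl-chroman-2-ols. Ring C of unit M closes by 6-exo-trig addition of the phenol oxygen to the carbonyl group. C-4 is set by the catalyst, whose diphenyl(silyloxy)methyl group shields one face of the iminium ion so that the arene adds to the open face, which for the S catalyst should correspond to the 4β configuration of the target; C-2 forms as an anomeric mixture that is irrelevant because this centre becomes sp2 in step 9. The step needs C- over O-alkylation and ortho over para attack on ring A: the soft iminium carbon favours C-attack, the para carbon is flanked by two benzyloxy groups, the other ortho position is blocked by unit T, and only the ortho adduct can cyclise to the lactol. No other free hydroxyl is present, and the benzoate ester and benzyl ethers are inert to the amine/carboxylic acid pair.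

**Step 9**
Reactants: 14 5,7-bis(benzyloxy)-4-(unit B-8-yl)-8-(unit T-4β-yl)chroman-2-ol
Product: 16 5,7-bis(benzyloxy)-4-(unit B-8-yl)-8-(unit T-4β-yl)-4H-chromene, via anomeric mesylate 15 (not isolated)
Conditions: MsCl, Et3N, CH2Cl2, 0 °C, then 40 °C
Reagents that add atoms: none
Why: Sulfonylation of the lactol hydroxyl and base-induced β-elimination (the glycal-forming dehydration of 2-deoxy lactols) give the enol ether without acid, removing the C-2 centre and leaving C-4 untouched.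

**Step 10**
Reactants: 16 5,7-bis(benzyloxy)-4-(unit B-8-yl)-8-(unit T-4β-yl)-4H-chromene; 17 4-bromo-1,2-bis(benzyloxy)benzene
Product: 21 benzylated trimer with free 3-OH in unit M (unit M 2,3-cis-3,4-trans), via epoxide 18 (not isolated), via aryllithium 19 (not isolated), via triarylalane 20 (not isolated)
Conditions: dimethyldioxirane (acetone solution), CH2Cl2, −78 to 0 °C, then evaporation; separately 17, n-BuLi, Et2O, −78 °C, then AlCl3 (one third equiv), toluene, 0 °C; the alane solution added to 18 in CH2Cl2, −78 to 0 °C; aqueous KNaC4H4O6 work-up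
Reagents that add atoms: dimethyldioxirane CC1(C)OO1
Why: Epoxidation of the enol ether should occur on the face anti to the pseudoaxial C-4 aryl group (setting C-3), and the Lewis acidic triarylalane then coordinates the epoxide oxygen and delivers an aryl group to C-2 on the same face (syn opening of an epoxy acetal, as known for 1,2-anhydro sugars with organoalanes), which sets C-2 cis to the 3-OH and trans to the C-4 aryl group.

**Step 11**
Reactants: 21 benzylated trimer with free 3-OH in unit M; 8 3,4,5-tris(benzyloxy)benzoic acid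
Product: 22 benzylated trimer bis[3,4,5-tris(benzyloxy)benzoate] (esters at O-3 of unit M and unit B; 19 benzyl ethers)
Conditions: DCC, DMAP, CH2Cl2, rt to 40 °C
Reagents that add atoms: none
Why: Steglich esterification of the only free hydroxyl (the hindered 3-OH of unit M) proceeds with retention at C-3.

**Step 12**
Reactants: 22 benzylated trimer bis[3,4,5-tris(benzyloxy)benzoate]
Product: 23 epicatechin-(4β→8)-epicatechin 3-O-gallate-(4β→8)-epicatechin 3-O-gallate (target)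
Conditions: H2 (1 atm), Pd(OH)2 on carbon, THF/MeOH/H2O, rt
Reagents that add atoms: none
Why: Catalytic hydrogenolysis removes all 19 benzyl ethers while the benzoate esters and the C–C interflavan bonds are inert, so no stereocentre is affected.

**Compound list**
1 | (−)-epicatechin, (2R,3R) | O[C@@H]1Cc2c(O)cc(O)cc2O[C@@H]1c1ccc(O)c(O)c1 | starting material
2 | 5,7,3',4'-tetra-O-benzyl-(−)-epicatechin | O[C@@H]1Cc2c(OCc9ccccc9)cc(OCc9ccccc9)cc2O[C@@H]1c8ccc(OCc9ccccc9)c(OCc9ccccc9)c8 | intermediate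
3 | 3,5,7,3',4'-penta-O-benzyl-(−)-epicatechin | C(c9ccccc9)O[C@@H]1Cc2c(OCc9ccccc9)cc(OCc9ccccc9)cc2O[C@@H]1c8ccc(OCc9ccccc9)c(OCc9ccccc9)c8 | intermediate
4 | 4β-(2-ethoxyethoxy)-3,5,7,3',4'-penta-O-benzylepicatechin (2,3-cis, 3,4-trans) | CCOCCO[C@H]1c2c(OCc9ccccc9)cc(OCc9ccccc9)cc2O[C@H](c8ccc(OCc9ccccc9)c(OCc9ccccc9)c8)[C@@H]1OCc9ccccc9 | intermediate
5 | 3,5-bis(benzyloxy)phenol | Oc1cc(OCc2ccccc2)cc(OCc2ccccc2)c1 | starting material
6 | 4β-[2,4-bis(benzyloxy)-6-hydroxyphenyl]-3,5,7,3',4'-penta-O-benzylepicatechin (unit T carrying ring A of unit M) | Oc1cc(OCc9ccccc9)cc(OCc9ccccc9)c1[C@H]3c4c(OCc9ccccc9)cc(OCc9ccccc9)cc4O[C@H](c8ccc(OCc9ccccc9)c(OCc9ccccc9)c8)[C@@H]3OCc9ccccc9 | intermediate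
7 | 8-bromo-5,7,3',4'-tetra-O-benzylepicatechin | O[C@@H]1Cc2c(OCc9ccccc9)cc(OCc9ccccc9)c(Br)c2O[C@@H]1c8ccc(OCc9ccccc9)c(OCc9ccccc9)c8 | intermediate
8 | 3,4,5-tris(benzyloxy)benzoic acid | OC(=O)c1cc(OCc2ccccc2)c(OCc2ccccc2)c(OCc2ccccc2)c1 | starting material
9 | 8-bromo-5,7,3',4'-tetra-O-benzylepicatechin 3-O-[3,4,5-tris(benzyloxy)benzoate] | O=C(O[C@@H]1Cc2c(OCc9ccccc9)cc(OCc9ccccc9)c(Br)c2O[C@@H]1c8ccc(OCc9ccccc9)c(OCc9ccccc9)c8)c7cc(OCc9ccccc9)c(OCc9ccccc9)c(OCc9ccccc9)c7 | intermediate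
10 | (E)-2-(3,3-diethoxyprop-1-en-1-yl)-4,4,5,5-tetramethyl-1,3,2-dioxaborolane | CCOC(OCC)/C=C/B1OC(C)(C)C(C)(C)O1 | starting material
11 | 8-[(E)-3,3-diethoxyprop-1-enyl]-5,7,3',4'-tetra-O-benzylepicatechin 3-O-[3,4,5-tris(benzyloxy)benzoate] | CCOC(OCC)/C=C/c1c(OCc9ccccc9)cc(OCc9ccccc9)c2c1O[C@H](c8ccc(OCc9ccccc9)c(OCc9ccccc9)c8)[C@H](OC(=O)c7cc(OCc9ccccc9)c(OCc9ccccc9)c(OCc9ccccc9)c7)C2 | intermediate
12 | (E)-3-(unit B-8-yl)prop-2-enal | O=C/C=C/c1c(OCc9ccccc9)cc(OCc9ccccc9)c2c1O[C@H](c8ccc(OCc9ccccc9)c(OCc9ccccc9)c8)[C@H](OC(=O)c7cc(OCc9ccccc9)c(OCc9ccccc9)c(OCc9ccccc9)c7)C2 | intermediate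
13 | 3-[4,6-bis(benzyloxy)-2-hydroxy-3-(unit T-4β-yl)phenyl]-3-(unit B-8-yl)propanal, C-3 configured as C-4 of unit M in the target | O=CC[C@@H](c2c(OCc9ccccc9)cc(OCc9ccccc9)c3c2O[C@H](c8ccc(OCc9ccccc9)c(OCc9ccccc9)c8)[C@H](OC(=O)c7cc(OCc9ccccc9)c(OCc9ccccc9)c(OCc9ccccc9)c7)C3)c1c(OCc9ccccc9)cc(OCc9ccccc9)c([C@H]3c4c(OCc9ccccc9)cc(OCc9ccccc9)cc4O[C@H](c8ccc(OCc9ccccc9)c(OCc9ccccc9)c8)[C@@H]3OCc9ccccc9)c1O | intermediate
14 | 5,7-bis(benzyloxy)-4-(unit B-8-yl)-8-(unit T-4β-yl)chroman-2-ol, C-4 as in the target, both C-2 anomers | OC1C[C@@H](c2c(OCc9ccccc9)cc(OCc9ccccc9)c3c2O[C@H](c8ccc(OCc9ccccc9)c(OCc9ccccc9)c8)[C@H](OC(=O)c7cc(OCc9ccccc9)c(OCc9ccccc9)c(OCc9ccccc9)c7)C3)c2c(OCc9ccccc9)cc(OCc9ccccc9)c([C@H]3c4c(OCc9ccccc9)cc(OCc9ccccc9)cc4O[C@H](c8ccc(OCc9ccccc9)c(OCc9ccccc9)c8)[C@@H]3OCc9ccccc9)c2O1 | intermediate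
15 | 2-O-methanesulfonate of 14 | CS(=O)(=O)OC1C[C@@H](c2c(OCc9ccccc9)cc(OCc9ccccc9)c3c2O[C@H](c8ccc(OCc9ccccc9)c(OCc9ccccc9)c8)[C@H](OC(=O)c7cc(OCc9ccccc9)c(OCc9ccccc9)c(OCc9ccccc9)c7)C3)c2c(OCc9ccccc9)cc(OCc9ccccc9)c([C@H]3c4c(OCc9ccccc9)cc(OCc9ccccc9)cc4O[C@H](c8ccc(OCc9ccccc9)c(OCc9ccccc9)c8)[C@@H]3OCc9ccccc9)c2O1 | intermediate
16 | 5,7-bis(benzyloxy)-4-(unit B-8-yl)-8-(unit T-4β-yl)-4H-chromene | C1=C[C@@H](c2c(OCc9ccccc9)cc(OCc9ccccc9)c3c2O[C@H](c8ccc(OCc9ccccc9)c(OCc9ccccc9)c8)[C@H](OC(=O)c7cc(OCc9ccccc9)c(OCc9ccccc9)c(OCc9ccccc9)c7)C3)c2c(OCc9ccccc9)cc(OCc9ccccc9)c([C@H]3c4c(OCc9ccccc9)cc(OCc9ccccc9)cc4O[C@H](c8ccc(OCc9ccccc9)c(OCc9ccccc9)c8)[C@@H]3OCc9ccccc9)c2O1 | intermediate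
17 | 4-bromo-1,2-bis(benzyloxy)benzene | Brc1ccc(OCc2ccccc2)c(OCc2ccccc2)c1 | starting material
18 | 2,3-epoxide of 16, oxirane trans to the C-4 aryl group | O5[C@@H]6[C@@H](c2c(OCc9ccccc9)cc(OCc9ccccc9)c3c2O[C@H](c8ccc(OCc9ccccc9)c(OCc9ccccc9)c8)[C@H](OC(=O)c7cc(OCc9ccccc9)c(OCc9ccccc9)c(OCc9ccccc9)c7)C3)c1c(OCc9ccccc9)cc(OCc9ccccc9)c([C@H]3c4c(OCc9ccccc9)cc(OCc9ccccc9)cc4O[C@H](c8ccc(OCc9ccccc9)c(OCc9ccccc9)c8)[C@@H]3OCc9ccccc9)c1O[C@@H]65 | intermediate
19 | 3,4-bis(benzyloxy)phenyllithium | [Li]c1ccc(OCc2ccccc2)c(OCc2ccccc2)c1 | intermediate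
20 | tris[3,4-bis(benzyloxy)phenyl]alane | [Al](c1ccc(OCc2ccccc2)c(OCc2ccccc2)c1)(c1ccc(OCc2ccccc2)c(OCc2ccccc2)c1)c1ccc(OCc2ccccc2)c(OCc2ccccc2)c1 | intermediate
21 | benzylated epicatechin-(4β→8)-epicatechin-(4β→8)-epicatechin: unit T 3,5,7,3',4'-penta-O-benzyl; unit M 5,7,3',4'-tetra-O-benzyl with free 3-OH; unit B 5,7,3',4'-tetra-O-benzyl 3-O-[3,4,5-tris(benzyloxy)benzoate] | O[C@@H]1[C@@H](c2c(OCc9ccccc9)cc(OCc9ccccc9)c3c2O[C@H](c8ccc(OCc9ccccc9)c(OCc9ccccc9)c8)[C@H](OC(=O)c7cc(OCc9ccccc9)c(OCc9ccccc9)c(OCc9ccccc9)c7)C3)c2c(OCc9ccccc9)cc(OCc9ccccc9)c([C@H]3c4c(OCc9ccccc9)cc(OCc9ccccc9)cc4O[C@H](c8ccc(OCc9ccccc9)c(OCc9ccccc9)c8)[C@@H]3OCc9ccccc9)c2O[C@@H]1c8ccc(OCc9ccccc9)c(OCc9ccccc9)c8 | intermediate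
22 | as 21 but with a 3,4,5-tris(benzyloxy)benzoate ester also at O-3 of unit M (19 benzyl ethers) | O=C(O[C@@H]1[C@@H](c2c(OCc9ccccc9)cc(OCc9ccccc9)c3c2O[C@H](c8ccc(OCc9ccccc9)c(OCc9ccccc9)c8)[C@H](OC(=O)c7cc(OCc9ccccc9)c(OCc9ccccc9)c(OCc9ccccc9)c7)C3)c2c(OCc9ccccc9)cc(OCc9ccccc9)c([C@H]3c4c(OCc9ccccc9)cc(OCc9ccccc9)cc4O[C@H](c8ccc(OCc9ccccc9)c(OCc9ccccc9)c8)[C@@H]3OCc9ccccc9)c2O[C@@H]1c8ccc(OCc9ccccc9)c(OCc9ccccc9)c8)c7cc(OCc9ccccc9)c(OCc9ccccc9)c(OCc9ccccc9)c7 | intermediate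
23 | epicatechin-(4β→8)-epicatechin 3-O-gallate-(4β→8)-epicatechin 3-O-gallate (CNP0279403.1) | O=C(O[C@@H]1[C@@H](c2c(O)cc(O)c3c2O[C@H](c2ccc(O)c(O)c2)[C@H](OC(=O)c2cc(O)c(O)c(O)c2)C3)c2c(O)cc(O)c([C@H]3c4c(O)cc(O)cc4O[C@H](c4ccc(O)c(O)c4)[C@@H]3O)c2O[C@@H]1c1ccc(O)c(O)c1)c1cc(O)c(O)c(O)c1 | target

**Totals**
Total step count: 12.
Longest linear sequence: 9 steps (1, 5, 6, 7, 8, 9, 10, 11, 12; the branch through steps 2–4 is equally long).

**Steps most likely to fail**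

Step 8. Iminium formation and conjugate addition may be too slow because the β-aryl group of 12 is di-ortho-substituted and strongly electron-donating. Attack may occur at the ring carbon para to the hydroxyl. The two chiral partners may erode the facial control of the catalyst. Fallback (sets out from 12 and 6, comes back at 14): Pinnick oxidation of 12 (NaClO2, NaH2PO4, 2-methyl-2-butene) should give the (E)-acrylic acid F1. Acid-mediated hydroarylation and lactonisation of 6 with F1 (CF3CO2H in CH2Cl2, 0 °C), the known route from electron-rich phenols and cinnamic acids to 4-aryl-3,4-dihydrocoumarins, should give the dihydrocoumarin F2 after separation of the C-4 epimers (substrate control only). Reduction of the aryl lactone, the more electrophilic ester, with i-Bu2AlH at −78 °C should give lactol 14.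

Step 10. The epoxide may open through a free oxocarbenium ion with loss of syn delivery, the epoxy acetal may rearrange to the 3-ketone, or an aryl group may be transferred to the gallate carbonyl. Fallback (sets out from 2, 8 and 4, comes back at 22): the classical order of interflavan couplings. Steglich esterification of 2 with 8 should give the benzylated epicatechin gallate F3. DDQ with 2-ethoxyethanol should give its 4β-(2-ethoxyethoxy) derivative F4. TMSOTf-promoted coupling of F4 with excess F3 should give the 4β→8 dimer F5. TMSOTf-promoted coupling of 4 with F5 at C-8 of its upper unit should give 22; a 4→6 regioisomer would have to be separated.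

Step 7. Oxidative addition at the di-ortho-substituted electron-rich bromide may be slow, protodebromination may compete, and the base may partly cleave the gallate. Fallback (sets out from 7, comes back at 12): t-BuMe2SiCl and imidazole should give the silyl ether F6. Bromine–lithium exchange (n-BuLi, THF, −78 °C) followed by DMF should give the 8-carbaldehyde F7. Wittig olefination with Ph3P=CHCHO should give the silylated (E)-enal F8. n-Bu4NF buffered with AcOH should give the hydroxy enal F9. Steglich esterification of F9 with 8 should give 12.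

**Further compounds**
F1 | step 8 | (E)-3-(unit B-8-yl)prop-2-enoic acid | OC(=O)/C=C/c1c(OCc9ccccc9)cc(OCc9ccccc9)c2c1O[C@H](c8ccc(OCc9ccccc9)c(OCc9ccccc9)c8)[C@H](OC(=O)c7cc(OCc9ccccc9)c(OCc9ccccc9)c(OCc9ccccc9)c7)C2
F2 | step 8 | 5,7-bis(benzyloxy)-4-(unit B-8-yl)-8-(unit T-4β-yl)chroman-2-one, C-4 as in the target | O=C1C[C@@H](c2c(OCc9ccccc9)cc(OCc9ccccc9)c3c2O[C@H](c8ccc(OCc9ccccc9)c(OCc9ccccc9)c8)[C@H](OC(=O)c7cc(OCc9ccccc9)c(OCc9ccccc9)c(OCc9ccccc9)c7)C3)c2c(OCc9ccccc9)cc(OCc9ccccc9)c([C@H]3c4c(OCc9ccccc9)cc(OCc9ccccc9)cc4O[C@H](c8ccc(OCc9ccccc9)c(OCc9ccccc9)c8)[C@@H]3OCc9ccccc9)c2O1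
F3 | step 10 | 5,7,3',4'-tetra-O-benzylepicatechin 3-O-[3,4,5-tris(benzyloxy)benzoate] | O=C(O[C@@H]1Cc2c(OCc9ccccc9)cc(OCc9ccccc9)cc2O[C@@H]1c8ccc(OCc9ccccc9)c(OCc9ccccc9)c8)c7cc(OCc9ccccc9)c(OCc9ccccc9)c(OCc9ccccc9)c7
F4 | step 10 | 4β-(2-ethoxyethoxy)-5,7,3',4'-tetra-O-benzylepicatechin 3-O-[3,4,5-tris(benzyloxy)benzoate] | CCOCCO[C@H]1c2c(OCc9ccccc9)cc(OCc9ccccc9)cc2O[C@H](c8ccc(OCc9ccccc9)c(OCc9ccccc9)c8)[C@@H]1OC(=O)c7cc(OCc9ccccc9)c(OCc9ccccc9)c(OCc9ccccc9)c7
F5 | step 10 | benzylated epicatechin 3-O-gallate-(4β→8)-epicatechin 3-O-gallate dimer (both units 5,7,3',4'-tetra-O-benzyl, both esters 3,4,5-tris(benzyloxy)benzoates) | O=C(O[C@@H]1[C@@H](c2c(OCc9ccccc9)cc(OCc9ccccc9)c3c2O[C@H](c8ccc(OCc9ccccc9)c(OCc9ccccc9)c8)[C@H](OC(=O)c7cc(OCc9ccccc9)c(OCc9ccccc9)c(OCc9ccccc9)c7)C3)c2c(OCc9ccccc9)cc(OCc9ccccc9)cc2O[C@@H]1c8ccc(OCc9ccccc9)c(OCc9ccccc9)c8)c7cc(OCc9ccccc9)c(OCc9ccccc9)c(OCc9ccccc9)c7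
F6 | step 7 | 8-bromo-3-O-(tert-butyldimethylsilyl)-5,7,3',4'-tetra-O-benzylepicatechin | CC(C)(C)[Si](C)(C)O[C@@H]1Cc2c(OCc9ccccc9)cc(OCc9ccccc9)c(Br)c2O[C@@H]1c8ccc(OCc9ccccc9)c(OCc9ccccc9)c8
F7 | step 7 | 3-O-(tert-butyldimethylsilyl)-5,7,3',4'-tetra-O-benzylepicatechin-8-carbaldehyde | CC(C)(C)[Si](C)(C)O[C@@H]1Cc2c(OCc9ccccc9)cc(OCc9ccccc9)c(C=O)c2O[C@@H]1c8ccc(OCc9ccccc9)c(OCc9ccccc9)c8
F8 | step 7 | (E)-3-[3-O-(tert-butyldimethylsilyl)-5,7,3',4'-tetra-O-benzylepicatechin-8-yl]prop-2-enal | CC(C)(C)[Si](C)(C)O[C@@H]1Cc2c(OCc9ccccc9)cc(OCc9ccccc9)c(/C=C/C=O)c2O[C@@H]1c8ccc(OCc9ccccc9)c(OCc9ccccc9)c8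
F9 | step 7 | (E)-3-(5,7,3',4'-tetra-O-benzylepicatechin-8-yl)prop-2-enal | O[C@@H]1Cc2c(OCc9ccccc9)cc(OCc9ccccc9)c(/C=C/C=O)c2O[C@@H]1c8ccc(OCc9ccccc9)c(OCc9ccccc9)c8
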